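Readings and results are simulated with constants of no real substance.

The meeting began from the slowness of the step from target to over-reaction product: in the blue run it barely shows, with 0.4% at 4.00 min.

| flask | starting material | remark | time |
|---|---|---|---|
| blue | 0.66 mM | run made earlier |  |
| Monday's | 0.60 mM |  | 15 min |
| Saturday's | 1.2 mM |  | 15 min |
| Sunday's | 2.5 mM |  | 15 min |
| Wednesday's | 5.0 mM |  | 15 min |
| Tuesday's | 10 mM |  | 15 min |

blue run (percent of the starting material charged)

| time / min | target / % | over-reaction product / % | starting material / % |
|---|---|---|---|
| 0.500 | 0.7 | 0 | 82.5 |
| 1.33 | 1.4 | 0 | 63.3 |
| 2.50 | 2.1 | 0 | 46.1 |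
| 4.00 | 5.2 | 0.4 | 34.7 |
| 5.00 | 4.3 | 0 | 29.5 |

(scatter of a reading: 0.5 percentage points)

- "hardly changes" means that all values lie within two and a half points (for a concentration: within two and a half percent of the largest)

- share of target in all that became target or over-reaction product for Monday's, Saturday's, Sunday's, Wednesday's, Tuesday's, in this order
- the shape of the row from first to last (hardly changes / falls, then rises / falls all the way / rises all the way / rises, then falls)

I proposed treating the asked share, the selectivity, as a clock rather than a yield. It equals one over one plus [over-reaction product]/[target], and if over-reaction is first order, [over-reaction product] is a constant times the area under the target curve. That ratio then depends on the shape of the target curve in time and not on its height.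

I read the constant from the blue run. Target climbs about steadily up to 4.00 min, so its area is that of a triangle. The last two readings then give 0.0187 min⁻¹, the over-reaction constant, the fraction of target passing on per minute. I conceded that this is a weak reading, since 0.4% is less than the scatter of 0.5 percentage points, and zero cannot be excluded.

If target then holds its level up to 15 min, the ratio is 0.243 and the share 80.4%. I assumed that the target curve keeps this shape at each charge, so I expected a flat row near that share.

The forecast put the row at 96%, 96%, 95%, 95% and 94%, shape hardly changes, holding that “even a bimolecular over-reaction should shift the share only slightly”. We agreed on the shape and differed on the height.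

From Monday's to Tuesday's, the flasks give 80.2%, 80.2%, 80.2%, 80.2% and 80.2%, shape hardly changes.

    intermediate B ⇌ target (K = 0.160, k = 0.110 min⁻¹)
    intermediate A → target (k = 0.190 min⁻¹)
    starting material ⇌ intermediate A (K = 0.530, k = 0.120 min⁻¹)
    intermediate B ⇌ intermediate C (K = 2.00, k = 0.160 min⁻¹)
    target → over-reaction product (k = 0.0190 min⁻¹)
    starting material → intermediate B (k = 0.0690 min⁻¹)
    starting material ⇌ dormant form (K = 1.20, k = 0.200 min⁻¹)

In Monday's flask, the relaxation half-life of intermediate B and target by the step joining them alone, both ways together, is 0.869 min, shorter than the run time of 15 min. Between 7.50 min and 15.0 min, target there goes from 5.20% to 4.99% while over-reaction product goes from 0.502% to 1.23%. That puts [over-reaction product]/[target] in Monday's flask at 0.246 at 15.0 min, against 0.243 from the over-reaction constant. In Tuesday's flask at 7.50 min, the constant gives 0.103 and the flask holds 0.0966.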